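**Analysis of the target**

The target (C21H22O6) is an open-chain 2'-hydroxychalcone. Ring A (C1'–C6') carries the cinnamoyl group at C1', hydroxyls at C2' and C4', a methoxy group at C6' and, at C3', a (Z)-3-hydroxy-3-methylbut-1-enyl arm (C1''=C2''–C3''(CH3)2OH); ring B is a 4-hydroxyphenyl group joined through an E-enone. There is no stereocentre, so the stereochemical content is two alkene geometries: the E-enone is the thermodynamic isomer, whereas the Z-alkene of the arm, conjugated to the arene and flanked by two ortho oxygens, is not. The molecule is fragile on both sides of neutrality: acid ionises the tertiary allylic carbinol and the cis-disposed O2' or O4' then closes a chromene, while base lets the 2'-phenoxide add to the enone and gives the 5-methoxyflavanone. The enone also excludes late reductions such as an alkyne semi-hydrogenation, and light or metal hydrides could relax the Z-alkene to E. The difficulty is therefore to write a Z-styrene on a pentasubstituted, electron-rich arene next to an enone, and to unveil four hydroxyl groups at the end without acid or base. The strategy rests on the 1,6-relationship of O2' and the carbinol oxygen: the chain O2'–C2'–C3'–C1''=C2''–C3''–O needs one bridging atom to become an eight-membered ring, and in such a ring, fused to ring A, the C1''=C2'' bond can only be Z. A second feature is used as well: O2' is the oxygen that a flavanone holds as O1, so a flavanone delivers the whole C15 skeleton with O2' already set apart from O4' and O4.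

**Retrosynthetic reasoning**

14 from 13. The last operation should form no carbon–carbon bond and should run near neutrality. The four hydroxyl groups of 14 are drawn back to silicon: aryl tert-butyldimethylsilyl (TBS) ethers at O4' and O4, and one diphenylsilylene unit spanning O2' and the carbinol oxygen. This is 13. Four Si–O bonds are cut, all by one buffered fluoride treatment. The gain is a precursor in which the phenol/carbinol pair that would form a chromene is tied up on one silicon atom.

13 from 12. In 13 the arm alkene C1''=C2'' lies in an eight-membered ring. This bond is cut and each carbon is capped with a methylene group: C1'' becomes the inner carbon of a vinyl group on C3', and C2'' the inner carbon of a 1,1-dimethylallyl group held on silicon. This is 12. A cut at C3'–C1'' would need a Z-alkenyl metal whose geometry has to be made elsewhere, and a cut at C2''–C3'' would need a carbonyl addition that the chalcone enone does not tolerate. The chosen cut is the only one that lets ring size dictate geometry. The forward reaction must be a ring-closing metathesis that closes a medium ring faster than it couples two molecules and that leaves the enone alone.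

12 from 6 and 9. 12 is a chalcone silylated at O2'. The Si–O2' bond is cut to the chalcone 2'-phenoxide 11 and the chlorosilane 9. In the retrosynthetic sense 11 is then closed by joining O2' to the β-carbon of the enone, which gives the flavanone 6 by way of its enolate 10. This brings three gains:
- O2' needs no protecting-group manoeuvre, because it is the ring oxygen until the moment it is silylated.
- The enone stays hidden while ring A is functionalised.
- The C15 skeleton never has to be made by an aldol condensation, which aryl silyl ethers would not survive.

Forward, a non-nucleophilic base must trigger β-elimination from 10 and the phenoxide must be trapped on silicon in the same flask.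

9 from 7 and 8. One Si–O bond is cut. The hindered tertiary alcohol 8 goes onto silicon first, because substitution of 7 by a tertiary alcohol stops after one chloride. The remaining Si–Cl is then available for the phenoxide.

6 from 4 and 5, and 4 from 3. The C8–vinyl bond is cut to the aryl iodide 4 and the vinylstannane 5. The C8–I bond is cut to the arene 3. C8 is chosen because it becomes C3' on ring opening. A neutral tin reagent is preferred because boron-based vinyl donors need hot base and, as trifluoroborates, release fluoride; both endanger aryl silyl ethers. The iodination must select C8 over C6, which is expected once O5 is an ether.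

3 from 2, and 2 from 1. The O5–CH3 bond and the two aryl O–Si bonds are cut, back to naringenin 1. The order is fixed by reactivity: the hydrogen bond of the 5-OH to the carbonyl keeps it out of the silylation, and only then is it methylated, under neutral conditions.

**Alternatives that were turned down**

Alternative 1: The Z-alkene is inherited from the C3=C4 bond of a coumarin, and the disconnection removes the two methyl groups of the carbinol. In the forward key step 8-bromo-7-methoxy-5-(tert-butyldimethylsilyloxy)coumarin A2 would take up a methyl Grignard reagent twice at the lactone carbonyl, with a lanthanide chloride additive to suppress conjugate addition. The lactone opens and gives the bromophenol A1 with the Z-arm in place.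
- For: the geometry comes from a six-membered ring and is beyond doubt, and the step is old chemistry. On Z-control this alternative is at least as strong as the chosen route, probably stronger.
- Against: A1 is only ring A. The bromine must still become the cinnamoyl group by halogen–metal exchange next to a free phenol and a free tertiary alcohol, or after extra protection steps. Acylation at a carbon flanked by two ortho substituents is slow, and ring B has yet to be attached. All of this is done while the acid-labile pair of carbinol and ortho-phenol is exposed; that pair is the very combination from which such coumarin adducts usually dehydrate to chromenes. A2 itself needs a regiodefined synthesis.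
- Comparison: the chosen route buys the complete C15 skeleton in 1, so the chalcone is never built on the crowded arene. Its bridge protects the phenol/carbinol pair in the same act that fixes the geometry. It gives up the certainty of the coumarin lock.

Alternative 2: The enone is cut on both sides of the carbonyl carbon. The aryl iodide A4, which already carries the Z-arm, would be joined to 4-acetoxystyrene A5 in a carbonylative Heck reaction to give the protected chalcone A3.
- For: the step is convergent and forms two carbon–carbon bonds at once. The E-enone follows from the syn-insertion and syn-elimination sequence. The enone appears late, so earlier steps need not tolerate it; on this point it is stronger than the chosen route, which carries a masked enone from the start.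
- Against: A4 is electron-rich and doubly ortho-substituted, and capture of a hindered acylpalladium by a styrene is demanding even for unhindered aryl halides. Direct Heck coupling without carbonylation and reduction compete. The palladium hydride formed in each turnover can isomerise the Z-alkene of the arm. Above all, the Z-arm is not made in this step, so the real problem is only moved into the synthesis of A4.
- Comparison: the chosen route solves the geometry in the step that forms the arm and needs no three-component coupling at a hindered centre.

Alternative 3: Ring A itself is made last, from the styrylpyrone A7 and the lithium dienolate of the lactone A8. The α-carbon of the dienolate would add to the pyrone carbonyl (bond C3'–C4') and the pyrone opens. The freed enolate carbon (former pyrone C5) then closes onto the lactone carbonyl (bond C1'–C2'). The lactone oxygen leaves as the tertiary alkoxide and the ring aromatises to A6, the target silylated only at the ring B phenol.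
- For: it is by far the shortest plan and needs one protecting group. The Z-geometry is carried by the lactone ring. The substitution pattern of ring A follows from connectivity without any aromatic substitution. On step economy and regiocontrol it is stronger than the chosen route.
- Against: every stage of the cascade is conjecture. The dienolate can react at its γ-carbon. The pyrone offers C6 and the styryl terminus as conjugate acceptors. The ring-opened enolate can O-acylate or re-close to a pyrone. Before aromatisation the tertiary alkoxide can be lost by elimination along the arm instead of by acyl substitution. Nothing in the structures enforces the required choices.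
- Comparison: the chosen route uses only known reaction types and concentrates its risk in one ring closure for which the structure gives a clear argument.

Key step: step 7

Remarks: TBS = tert-butyldimethylsilyl. C2 of the flavanone intermediates becomes an sp2 carbon in step 6, so racemic naringenin would serve equally; the (S)-series is drawn. Flavanone positions O1, C8a, C8, C7, C6, C5 and C4a become chalcone positions O2', C2', C3', C4', C5', C6' and C1'. The flavanones are named as chroman-4-ones to keep the two numbering systems apart.

**Route**

Step 1
Reactants: 1 (S)-naringenin
Product: 2 (2S)-5-hydroxy-7-(TBS-oxy)-2-[4-(TBS-oxy)phenyl]chroman-4-one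
Conditions: TBSCl (2.2 equiv), imidazole, DMF, 0 °C to rt
Reagents that add atoms: tert-butyldimethylsilyl chloride, CC(C)(C)[Si](C)(C)Cl
Why: Silyl ether formation; the 7-OH and the ring B OH are free phenols and react fast, whereas the 5-OH is held in a hydrogen bond to the C4 carbonyl and is far less nucleophilic, so two equivalents should stop at the bis-ether, and imidazole does not disturb the flavanone.

Step 2
Reactants: 2 (2S)-5-hydroxy-7-(TBS-oxy)-2-[4-(TBS-oxy)phenyl]chroman-4-one
Product: 3 (2S)-5-methoxy-7-(TBS-oxy)-2-[4-(TBS-oxy)phenyl]chroman-4-one
Conditions: MeOH, PPh3, DIAD, THF, 0 °C to rt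
Reagents that add atoms: methanol, CO
Why: Mitsunobu etherification; the phosphine–azodicarboxylate betaine deprotonates the chelated phenol and activates methanol, and the phenoxide is methylated by SN2 under neutral conditions, which avoids the carbonate bases that open flavanones and strip aryl silyl ethers; chelated ortho-acyl phenols are known to etherify in this way.

Step 3
Reactants: 3 (2S)-5-methoxy-7-(TBS-oxy)-2-[4-(TBS-oxy)phenyl]chroman-4-one
Product: 4 (2S)-8-iodo-5-methoxy-7-(TBS-oxy)-2-[4-(TBS-oxy)phenyl]chroman-4-one
Conditions: N-iodosuccinimide (1.05 equiv), DMF, rt, dark
Reagents that add atoms: N-iodosuccinimide, O=C1CCC(=O)N1I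
Why: Electrophilic aromatic iodination; ring A has three oxygen donors and is far more reactive than ring B, and with O5 as an ether 5,7-dialkoxyflavonoids are iodinated at C8, which is para to the methoxy group and flanked by the tied-back ring oxygen, whereas C6 lies between the methoxy and the silyloxy group; the neutral reagent leaves silyl ethers and ketone alone.

Step 4
Reactants: 4 (2S)-8-iodo-5-methoxy-7-(TBS-oxy)-2-[4-(TBS-oxy)phenyl]chroman-4-one; 5 tributyl(vinyl)stannane
Product: 6 (2S)-8-vinyl-5-methoxy-7-(TBS-oxy)-2-[4-(TBS-oxy)phenyl]chroman-4-one
Conditions: Pd(PPh3)4 (5 mol %), CuI (10 mol %), degassed DMF, 80 °C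
Reagents that add atoms: none
Why: Stille coupling; oxidative addition of the aryl iodide to zerovalent palladium, transfer of the vinyl group from tin assisted by CuI, and reductive elimination; the medium is neutral and free of fluoride and alkoxide, so both aryl silyl ethers and the flavanone should survive.

Step 5
Reactants: 7 dichlorodiphenylsilane; 8 2-methylbut-3-en-2-ol
Product: 9 chloro(2-methylbut-3-en-2-yloxy)diphenylsilane
Conditions: Et3N (1.2 equiv), DMAP (5 mol %), CH2Cl2, 0 °C to rt; filtration, bulb-to-bulb distillation
Reagents that add atoms: none
Why: Nucleophilic substitution at silicon; a tertiary alcohol displaces one chloride of Ph2SiCl2 and a second displacement by another tertiary alcohol is much slower, as in the preparation of tert-butoxychlorodiphenylsilane, so the monoalkoxychlorosilane should be obtained.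

Step 6
Reactants: 6 (2S)-8-vinyl-5-methoxy-7-(TBS-oxy)-2-[4-(TBS-oxy)phenyl]chroman-4-one; 9 chloro(2-methylbut-3-en-2-yloxy)diphenylsilane
Product: 12 (E)-2'-O-[diphenyl(2-methylbut-3-en-2-yloxy)silyl]-3'-vinyl-6'-methoxy-4,4'-bis(TBS-oxy)chalcone, via potassium flavanone enolate 10 (not isolated), via potassium chalcone 2'-phenoxide 11 (not isolated)
Conditions: KN(SiMe3)2 (1.05 equiv), THF, –78 to 0 °C; then 9 (1.3 equiv), 0 °C to rt; pH 7 buffer, Et3N-deactivated silica
Reagents that add atoms: none
Why: E1cB ring opening followed by O-silylation; the base forms enolate 10, which expels the O1 phenoxide to give the much more stable ortho-acyl phenoxide 11 with the E-enone (the equatorial aryl group ends anti to the carbonyl), and 11 displaces chloride from 9; the base is non-nucleophilic, so the aryl silyl ethers stay, and 9 is added only after the opening so that the enolate is not silylated.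

Step 7
Reactants: 12 (E)-2'-O-[diphenyl(2-methylbut-3-en-2-yloxy)silyl]-3'-vinyl-6'-methoxy-4,4'-bis(TBS-oxy)chalcone
Product: 13 4,4'-bis-O-TBS derivative of the target in which O2' and the carbinol oxygen are bridged by SiPh2, an eight-membered benzo-fused 1,3-dioxa-2-silocine holding the Z-alkene C1''=C2''
Conditions: second-generation Hoveyda–Grubbs catalyst, RuCl2(=CH-C6H4-2-O-i-Pr)(SIMes) (10 mol %, two portions), toluene (0.002 M), 80 °C, Ar sparge
Reagents that add atoms: none
Why: This is ring-closing metathesis under a temporary silicon tether, the known route from bis(alkenyloxy)silanes to seven- to nine-membered cyclic silaketals; the same two alkene types, an ortho-vinylarene and an oxygen-bound 1,1-dimethylallyl group, are also known to close to six-membered chromenes. The catalyst should exchange its isopropoxybenzylidene for the C3' vinyl group, the more accessible alkene because the other hangs on a quaternary carbon, and the ruthenium arylmethylidene adds to the tethered alkene in a [2+2] step; the ruthenacyclobutane collapses to the ring alkene and Ru=CH2, which re-enters the cycle while ethylene is swept out by the argon stream. The eight-membered ring (C2', C3', C1'', C2'', C3'', O, Si, O) is closed at its C1''=C2'' bond, so ring and alkene form in the same event. No stereocentre is formed; the alkene geometry is controlled by the ring, because an E-alkene in an eight-membered ring that shares an edge with the arene would be prohibitively strained, and the reversible metathesis funnels material to the Z-ring. The step needs closure to win over dimerisation through the styrene and over reaction at the enone: high dilution, the geminal methyl groups and the two phenyl groups on silicon bring the alkenes together, and the enone is a 1,2-disubstituted, electron-poor alkene that enters metathesis slowly. Neither reacting alkene has an allylic hydrogen, so double-bond migration by ruthenium hydrides is not possible, and the two ortho silyloxy oxygens are too weakly basic to hold the arylmethylidene as a dormant chelate. The bridge keeps O2' and the carbinol oxygen masked, so the Z-product cannot close to a chromene.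

Step 8
Reactants: 13 the bridged bis-TBS ether of the target
Product: 14 target
Conditions: Bu4NF (5 equiv), AcOH (5 equiv), THF, 0 °C; pH 7 phosphate work-up
Reagents that add atoms: none
Why: Fluoride-mediated desilylation; fluoride attacks each silicon and cleaves the two Si–O bonds of the bridge and both aryl silyl ethers, while the equimolar acetic acid protonates the phenoxides and the alkoxide as they form, so the medium stays near neutral and neither the base-induced addition of O2' to the enone nor the acid-induced cyclodehydration of the Z-allylic alcohol should set in.

**Compound list**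

1 | (S)-naringenin | C1[C@H](OC2=CC(=CC(=C2C1=O)O)O)C3=CC=C(C=C3)O | starting material
2 | (2S)-5-hydroxy-7-(TBS-oxy)-2-[4-(TBS-oxy)phenyl]chroman-4-one | O=C1C[C@@H](c2ccc(O[Si](C)(C)C(C)(C)C)cc2)Oc2cc(O[Si](C)(C)C(C)(C)C)cc(O)c12 | intermediate
3 | (2S)-5-methoxy-7-(TBS-oxy)-2-[4-(TBS-oxy)phenyl]chroman-4-one | O=C1C[C@@H](c2ccc(O[Si](C)(C)C(C)(C)C)cc2)Oc2cc(O[Si](C)(C)C(C)(C)C)cc(OC)c12 | intermediate
4 | (2S)-8-iodo-5-methoxy-7-(TBS-oxy)-2-[4-(TBS-oxy)phenyl]chroman-4-one | O=C1C[C@@H](c2ccc(O[Si](C)(C)C(C)(C)C)cc2)Oc2c(I)c(O[Si](C)(C)C(C)(C)C)cc(OC)c12 | intermediate
5 | tributyl(vinyl)stannane | C=C[Sn](CCCC)(CCCC)CCCC | starting material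
6 | (2S)-8-vinyl-5-methoxy-7-(TBS-oxy)-2-[4-(TBS-oxy)phenyl]chroman-4-one | O=C1C[C@@H](c2ccc(O[Si](C)(C)C(C)(C)C)cc2)Oc2c(C=C)c(O[Si](C)(C)C(C)(C)C)cc(OC)c12 | intermediate
7 | dichlorodiphenylsilane | Cl[Si](Cl)(c1ccccc1)c1ccccc1 | starting material
8 | 2-methylbut-3-en-2-ol | CC(C)(O)C=C | starting material
9 | chloro(2-methylbut-3-en-2-yloxy)diphenylsilane | CC(C)(C=C)O[Si](Cl)(c1ccccc1)c1ccccc1 | intermediate
10 | potassium C3=C4 enolate of 6 | [K+].[O-]C1=C[C@@H](c2ccc(O[Si](C)(C)C(C)(C)C)cc2)Oc2c(C=C)c(O[Si](C)(C)C(C)(C)C)cc(OC)c12 | intermediate
11 | potassium 2'-phenoxide of (E)-3'-vinyl-6'-methoxy-4,4'-bis(TBS-oxy)chalcone | [K+].COc1cc(O[Si](C)(C)C(C)(C)C)c(C=C)c([O-])c1C(=O)/C=C/c1ccc(O[Si](C)(C)C(C)(C)C)cc1 | intermediate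
12 | (E)-2'-O-[diphenyl(2-methylbut-3-en-2-yloxy)silyl]-3'-vinyl-6'-methoxy-4,4'-bis(TBS-oxy)chalcone | COc1cc(O[Si](C)(C)C(C)(C)C)c(C=C)c(O[Si](c2ccccc2)(c2ccccc2)OC(C)(C)C=C)c1C(=O)/C=C/c1ccc(O[Si](C)(C)C(C)(C)C)cc1 | intermediate
13 | 4,4'-bis-O-TBS derivative of the target bridged from O2' to the carbinol oxygen by SiPh2 (Z ring alkene, E-enone) | COc1cc(O[Si](C)(C)C(C)(C)C)c2/C=C\C(C)(C)O[Si](c3ccccc3)(c3ccccc3)Oc2c1C(=O)/C=C/c1ccc(O[Si](C)(C)C(C)(C)C)cc1 | intermediate
14 | target | COc1cc(O)c(/C=C\C(C)(C)O)c(O)c1C(=O)/C=C/c1ccc(O)cc1 | target

**Step count and risk**

Total step count: 8. Longest linear sequence: 7 steps (steps 1, 2, 3, 4, 6, 7 and 8 from 1); step 5 prepares 9 from 7 and 8.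

Step 7 (key step). Both alkenes are hindered: the styrene lies between two silyloxy groups and its partner is attached to a quaternary carbon. Initiation and closure of the strained eight-membered ring may therefore be slow, and intermolecular metathesis through the styrene, catalyst decay and thermal loss of the aryloxysilane bridge may overtake it. The fallback takes the Z-geometry from syn-hydrogenation of an alkyne while the enone is still hidden in the flavanone. It sets out from 4. Sonogashira coupling with 2-methylbut-3-yn-2-ol (PdCl2(PPh3)2, CuI, Et3N, THF) should give the 8-(3-hydroxy-3-methylbut-1-ynyl)chromanone F1. Semi-hydrogenation over Pd on CaCO3 poisoned with Pb(OAc)2, with quinoline, should give the 8-[(Z)-3-hydroxy-3-methylbut-1-enyl]chromanone F2. Ring opening with KN(SiMe3)2 (2.2 equiv, THF, –78 to 0 °C) and a cold AcOH quench should give the 4,4'-bis-O-TBS derivative of the target, F3. The buffered fluoride of step 8 then removes the two silyl groups, and the route is rejoined at 14.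

Step 6. The enolate may be silylated before it has opened, the opening may be incomplete, and the doubly ortho-substituted phenoxide may attack the bulky chlorosilane only slowly. Hydrolysis of the aryloxysilane on work-up or silyl exchange between phenoxides may follow. The fallback builds the bridge in the opposite order. It sets out from 6. The phenoxide 11 is generated as before and run into 7 (1.1 equiv, –78 °C), a smaller electrophile, to give the 2'-O-(chlorodiphenylsilyl)chalcone F4. Addition of 8 and imidazole then closes the second Si–O bond, and the route is rejoined at 12.

Step 3. Both free positions of ring A are activated by three oxygens and both lie next to the bulky silyloxy group, so attack at C6 or double iodination may compete. The fallback lets a free phenol direct the iodine. It sets out from 3. Opening with KN(SiMe3)2 and an AcOH quench should give 2'-hydroxy-6'-methoxy-4,4'-bis(TBS-oxy)chalcone F5. Iodination ortho to the chelated hydroxyl with benzyltrimethylammonium dichloroiodate and NaHCO3 in CH2Cl2–MeOH should give 2'-hydroxy-3'-iodo-6'-methoxy-4,4'-bis(TBS-oxy)chalcone F6. Stille coupling with 5 under the conditions of step 4 should give 2'-hydroxy-3'-vinyl-6'-methoxy-4,4'-bis(TBS-oxy)chalcone F7. Any F7 that closes to the flavanone is harmless, since KN(SiMe3)2 converts either form into the phenoxide, and the route is rejoined at 11 in step 6.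

Step 8. If the medium drifts to the basic side, the 2'-phenoxide adds to the enone and closes the flavanone. If it drifts to the acidic side, the carbinol ionises and closes irreversibly onto O2' or O4'. The fallback stays deliberately on the basic, reversible side and repairs the damage. It sets out from 13. Unbuffered Bu4NF in THF removes all silicon and may deliver the 8-[(Z)-3-hydroxy-3-methylbut-1-enyl]-5-O-methylnaringenin F8. F8 is reopened by β-elimination with excess KOH in degassed aqueous ethanol, the classical passage from a flavanone to its 2'-hydroxychalcone. The phenoxide solution is run into cold pH 7 phosphate buffer, and the route is rejoined at 14.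

**Further compounds**

F1 | step 7 | (2S)-8-(3-hydroxy-3-methylbut-1-ynyl)-5-methoxy-7-(TBS-oxy)-2-[4-(TBS-oxy)phenyl]chroman-4-one | O=C1C[C@@H](c2ccc(O[Si](C)(C)C(C)(C)C)cc2)Oc2c(C#CC(C)(C)O)c(O[Si](C)(C)C(C)(C)C)cc(OC)c12
F2 | step 7 | (2S)-8-[(Z)-3-hydroxy-3-methylbut-1-enyl]-5-methoxy-7-(TBS-oxy)-2-[4-(TBS-oxy)phenyl]chroman-4-one | O=C1C[C@@H](c2ccc(O[Si](C)(C)C(C)(C)C)cc2)Oc2c(/C=C\C(C)(C)O)c(O[Si](C)(C)C(C)(C)C)cc(OC)c12
F3 | step 7 | 4,4'-bis-O-TBS derivative of the target | COc1cc(O[Si](C)(C)C(C)(C)C)c(/C=C\C(C)(C)O)c(O)c1C(=O)/C=C/c1ccc(O[Si](C)(C)C(C)(C)C)cc1
F4 | step 6 | (E)-2'-O-(chlorodiphenylsilyl)-3'-vinyl-6'-methoxy-4,4'-bis(TBS-oxy)chalcone | COc1cc(O[Si](C)(C)C(C)(C)C)c(C=C)c(O[Si](Cl)(c2ccccc2)c2ccccc2)c1C(=O)/C=C/c1ccc(O[Si](C)(C)C(C)(C)C)cc1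
F5 | step 3 | (E)-2'-hydroxy-6'-methoxy-4,4'-bis(TBS-oxy)chalcone | COc1cc(O[Si](C)(C)C(C)(C)C)cc(O)c1C(=O)/C=C/c1ccc(O[Si](C)(C)C(C)(C)C)cc1
F6 | step 3 | (E)-2'-hydroxy-3'-iodo-6'-methoxy-4,4'-bis(TBS-oxy)chalcone | COc1cc(O[Si](C)(C)C(C)(C)C)c(I)c(O)c1C(=O)/C=C/c1ccc(O[Si](C)(C)C(C)(C)C)cc1
F7 | step 3 | (E)-2'-hydroxy-3'-vinyl-6'-methoxy-4,4'-bis(TBS-oxy)chalcone | COc1cc(O[Si](C)(C)C(C)(C)C)c(C=C)c(O)c1C(=O)/C=C/c1ccc(O[Si](C)(C)C(C)(C)C)cc1
F8 | step 8 | 7-hydroxy-8-[(Z)-3-hydroxy-3-methylbut-1-enyl]-2-(4-hydroxyphenyl)-5-methoxychroman-4-one (racemic at C2) | O=C1CC(c2ccc(O)cc2)Oc2c(/C=C\C(C)(C)O)c(O)cc(OC)c12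
A1 | alternative 1 | 2-bromo-5-(tert-butyldimethylsilyloxy)-6-[(Z)-3-hydroxy-3-methylbut-1-enyl]-3-methoxyphenol | COc1cc(O[Si](C)(C)C(C)(C)C)c(/C=C\C(C)(C)O)c(O)c1Br
A2 | alternative 1 | 8-bromo-7-methoxy-5-(tert-butyldimethylsilyloxy)coumarin | COc1cc(O[Si](C)(C)C(C)(C)C)c2ccc(=O)oc2c1Br
A3 | alternative 2 | 4-O-acetyl-2',4'-bis-O-(tert-butyldimethylsilyl) derivative of the target | COc1cc(O[Si](C)(C)C(C)(C)C)c(/C=C\C(C)(C)O)c(O[Si](C)(C)C(C)(C)C)c1C(=O)/C=C/c1ccc(OC(C)=O)cc1
A4 | alternative 2 | (Z)-4-[2,6-bis(tert-butyldimethylsilyloxy)-3-iodo-4-methoxyphenyl]-2-methylbut-3-en-2-ol | COc1cc(O[Si](C)(C)C(C)(C)C)c(/C=C\C(C)(C)O)c(O[Si](C)(C)C(C)(C)C)c1I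
A5 | alternative 2 | 4-acetoxystyrene | CC(=O)Oc1ccc(C=C)cc1
A6 | alternative 3 | 4-O-(tert-butyldimethylsilyl) derivative of the target | COc1cc(O)c(/C=C\C(C)(C)O)c(O)c1C(=O)/C=C/c1ccc(O[Si](C)(C)C(C)(C)C)cc1
A7 | alternative 3 | 4-methoxy-6-[(E)-2-[4-(tert-butyldimethylsilyloxy)phenyl]vinyl]pyran-2-one | COc1cc(=O)oc(/C=C/c2ccc(O[Si](C)(C)C(C)(C)C)cc2)c1
A8 | alternative 3 | 6,6-dimethyl-5,6-dihydropyran-2-one | CC1(C)CC=CC(=O)O1
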